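The easy step first: you wanted a quick number for the share of target and your hunch was red, so we count what target loses, not what it gains.

| setting | green | teal | red | grey |
|---|---|---|---|---|
| starting material | 0.095 M | 0.095 M | 0.095 M | 0.095 M |
| temperature | 40 °C | 70 °C | 10 °C |  |
| time | 80 min | 80 min | 80 min | 80 min |
| remark |  |  |  | at 10 °C until 15 min, from then on at 70 °C |

    starting material ⇌ other conformer (K1 = 0.61, k1 = 1.9 × 10⁻⁴ s⁻¹, Ea1 = 106 kJ mol⁻¹, ΔH1 = −21.0 kJ mol⁻¹)
    starting material → target (k2 = 1.7 × 10⁻⁴ s⁻¹, Ea2 = 109 kJ mol⁻¹)
    other conformer → isomer of the product A (k3 = 1.7 × 10⁻⁴ s⁻¹, Ea3 = 106 kJ mol⁻¹)
    target ⇌ isomer of the product B (K4 = 1.9, k4 = 4.5 × 10⁻⁴ s⁻¹, Ea4 = 116 kJ mol⁻¹, ΔH4 = −50.0 kJ mol⁻¹)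
    2 starting material → homo dimer (k5 = 8.9 × 10⁻⁴ M⁻¹ s⁻¹, Ea5 = 59.0 kJ mol⁻¹)
    starting material + target → side product (k6 = 0.0051 M⁻¹ s⁻¹, Ea6 = 73.0 kJ mol⁻¹)
    (constants at 70 °C)

- percent here means starting material units held: one homo dimer or side product counts as two
- for a step with 2 of a species take k times the square, and two of it per event
- all constants are for 70 °C and move with temperature by the activation energies and enthalpies
- in a conversion other conformer counts as not yet reacted

* the flask with the highest share of target in all that became target or isomer of the product A or isomer of the product B or side product ("all alike" if they lie within 1.5 percentage points) (green / teal / red / grey / all alike)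
* share of target in all that became target or isomer of the product A or isomer of the product B or side product, green
* share of target in all that became target or isomer of the product A or isomer of the product B or side product, teal
* share of target in all that became target or isomer of the product A or isomer of the product B or side product, red
* share of target in all that became target or isomer of the product A or isomer of the product B or side product, grey

We take the fraction kept. With starting material held near its charge c, target comes at a steady rate, so the average target in the flask has sat for t/2, where t is the run time. It leaves by two routes: to isomer of the product B with rate constant kB, and to side product with kS·c, a pseudo-first-order constant. Each side product counts as two units, so that route weighs double. Isomer of the product A comes by way of other conformer, not from target, so we leave it out of the count. With both constants moved to the flask's temperature by their activation energies, what target has lost holds, per unit of target,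

Λ = (kS·c + 0.5·kB)·t, and the share asked is y ≈ 1/(1 + Λ).

For red, this loss number Λ, what target has lost held per unit of target, comes to

Λ = 0.0105, so y ≈ 99.0%.

For green,

Λ = 0.222, so y ≈ 81.8%.

At 70 °C the premise is weak: the forward first-order exits give starting material a half-life of 32.1 min, shorter than the run. Teal and grey are therefore rough figures. We count grey from the change, over 65.0 min.

Teal: Λ = 3.41, so y ≈ 22.7%.

Grey: Λ = 2.77, so y ≈ 26.5%.

We back red, as you did.

The forecast also names red, with 98.9% there (98% to 99.5%), 80% for green (76% to 84%), 22% for teal (18% to 27%) and 26% for grey (21% to 31%). Its grounds for the cool flasks are that “target dominates what has formed”. Its green lies below ours.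

The simulation gives red with 98.9%, then green 81.1%, grey 25.1% and teal 22.3%.

In red at 80.0 min, starting material stood at 98.9% while its dimerisation had put 1.00% into homo dimer and target stood at 0.0246%. The red share means 0.0107 of other products per unit of target, beside Λ of 0.0105. By 800 min in red, starting material had fallen to 90.3%, with target at 0.225% and side product at 0.0223%. Stretched to that time, Λ becomes 0.105, which gives 90.5%, and the red flask's share there stands at 90.6%.

All constants were set for the occasion; the flask was simulated.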